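**Strategy.** The route rests on cutting the C7–C8 bond of the 19-membered lactam (ring B), where the C7 carbinol that carries the carbamate sits between the C6 methoxy carbon and the (Z)-C8=C9 trisubstituted alkene. One Nozaki–Hiyama–Kishi reaction joins an alkenylchromium at C8 to the C7 aldehyde, which forms that bond, closes ring B onto the benzene ring A and creates the C7 stereocentre. The precursor is an open-chain anilide: a C8–C21 arene segment ending in a (Z)-alkenyl iodide, acylated on nitrogen by a (2Z,4Z)-dienoyl chain that ends in the 6-methoxy C7 aldehyde. Both halves come from reagent-controlled allyl- and crotylborations and Z-selective olefinations.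

Key step: step 27

Remark: the target is taken exactly as written (2Z,4Z,8Z; 6S,7S,10S,11R,12S,14S,15R). Carbons are numbered along the ansa chain from the amide carbonyl C1 to the benzylic C15, the arene being C16–C21. The stereodescriptors of 37 and 38 were checked centre by centre against the target and agree with it.

**Arene segment (C8–C21)**

Step 1
Reactants: 1 2-hydroxy-5-methoxybenzaldehyde
Product: 2 2-hydroxy-5-methoxy-3-nitrobenzaldehyde
Conditions: HNO3 (1.05 equiv), AcOH, 10–15 °C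
Reagents that add atoms: nitric acid, O[N+](=O)[O-]
Why: Electrophilic aromatic nitration; C3 is ortho to the phenol and meta to the formyl group, and the para position of the phenol is blocked by the methoxy group.

Step 2
Reactants: 2 2-hydroxy-5-methoxy-3-nitrobenzaldehyde
Product: 3 2,5-dimethoxy-3-nitrobenzaldehyde
Conditions: Me2SO4, K2CO3, acetone, reflux
Reagents that add atoms: dimethyl sulfate, COS(=O)(=O)OC
Why: Williamson O-methylation of the acidic ortho-nitrophenol.

Step 3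
Reactants: 3 2,5-dimethoxy-3-nitrobenzaldehyde
Product: 5 (1R,2S)-1-(2,5-dimethoxy-3-nitrophenyl)-2-methylbut-3-en-1-ol, via borinate ester 4 (not isolated)
Conditions: cis-2-butene, KOt-Bu, n-BuLi, THF, −78 to −45 °C; (+)-Ipc2BOMe, −78 °C; BF3·OEt2; then 3, −78 °C; 3 M NaOH, 30% H2O2, 0 °C to rt
Reagents that add atoms: (Z)-crotyldiisopinocampheylborane, made in the flask from cis-2-butene, C/C=C\CB([C@H]1C[C@H]2C[C@@H]([C@@H]1C)C2(C)C)[C@H]1C[C@H]2C[C@@H]([C@@H]1C)C2(C)C
Why: Brown crotylboration through a closed chair transition state; the Z-crotyl geometry gives the 14,15-syn pair and the Ipc ligands of this antipode (from (−)-α-pinene) direct attack to the Re face of the aldehyde, giving 15R,14S.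

Step 4
Reactants: 5 (1R,2S)-1-(2,5-dimethoxy-3-nitrophenyl)-2-methylbut-3-en-1-ol
Product: 6 1-[(1R,2S)-1-methoxy-2-methylbut-3-en-1-yl]-2,5-dimethoxy-3-nitrobenzene
Conditions: Me3OBF4, 1,8-bis(dimethylamino)naphthalene, 4 Å MS, CH2Cl2, rt
Reagents that add atoms: trimethyloxonium tetrafluoroborate, C[O+](C)C.F[B-](F)(F)F
Why: O-methylation with Meerwein salt under base-free conditions, which spares the nitroarene and the stereocentres.

Step 5
Reactants: 6 1-[(1R,2S)-1-methoxy-2-methylbut-3-en-1-yl]-2,5-dimethoxy-3-nitrobenzene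
Product: 8 (3S,4R)-4-(2,5-dimethoxy-3-nitrophenyl)-4-methoxy-3-methylbutan-1-ol, via alkylborane 7 (not isolated)
Conditions: 9-BBN, THF, 0 °C to rt; 3 M NaOH, 30% H2O2, 0 °C
Reagents that add atoms: hydrogen peroxide, OO
Why: Hydroboration–oxidation; the bulky borane adds to the terminal carbon only (anti-Markovnikov) and the C–B bond is oxidised to the primary alcohol.

Step 6
Reactants: 8 (3S,4R)-4-(2,5-dimethoxy-3-nitrophenyl)-4-methoxy-3-methylbutan-1-ol
Product: 9 (3S,4R)-4-(2,5-dimethoxy-3-nitrophenyl)-4-methoxy-3-methylbutanal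
Conditions: Dess–Martin periodinane, CH2Cl2, 0 °C to rt
Reagents that add atoms: none
Why: Dess–Martin oxidation of a primary alcohol to the aldehyde; the α-carbon is a methylene, so nothing can epimerise.

Step 7
Reactants: 9 (3S,4R)-4-(2,5-dimethoxy-3-nitrophenyl)-4-methoxy-3-methylbutanal
Product: 11 (4R,6S,7R)-7-(2,5-dimethoxy-3-nitrophenyl)-7-methoxy-6-methylhept-1-en-4-ol, via borinate ester 10 (not isolated)
Conditions: (+)-Ipc2BOMe, CH2=CHCH2MgBr (0.95 equiv), Et2O, 0 °C to rt; then 9, −78 °C; 3 M NaOH, 30% H2O2, 0 °C to rt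
Reagents that add atoms: allyldiisopinocampheylborane, made in the flask from allylmagnesium bromide, C=CCB([C@H]1C[C@H]2C[C@@H]([C@@H]1C)C2(C)C)[C@H]1C[C@H]2C[C@@H]([C@@H]1C)C2(C)C
Why: Brown allylboration; the Ipc ligands steer the chair transition state to the Re face of the aldehyde, which sets the C12 carbinol under reagent control (descriptor R in 11, the configuration the target needs).

Step 8
Reactants: 11 (4R,6S,7R)-7-(2,5-dimethoxy-3-nitrophenyl)-7-methoxy-6-methylhept-1-en-4-ol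
Product: 12 1-[(1R,2S,4R)-1,4-dimethoxy-2-methylhept-6-en-1-yl]-2,5-dimethoxy-3-nitrobenzene
Conditions: Me3OBF4, 1,8-bis(dimethylamino)naphthalene, 4 Å MS, CH2Cl2, rt
Reagents that add atoms: trimethyloxonium tetrafluoroborate, C[O+](C)C.F[B-](F)(F)F
Why: Base-free Meerwein methylation of the secondary alcohol.

Step 9
Reactants: 12 1-[(1R,2S,4R)-1,4-dimethoxy-2-methylhept-6-en-1-yl]-2,5-dimethoxy-3-nitrobenzene
Product: 13 1-[(1R,2S,4S,5E)-1,4-dimethoxy-2-methylhept-5-en-1-yl]-2,5-dimethoxy-3-nitrobenzene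
Conditions: second-generation Grubbs catalyst (5 mol %), MeOH, 60 °C
Reagents that add atoms: none
Why: Olefin isomerisation by a ruthenium hydride formed from the carbene complex in methanol; addition–elimination moves the terminal double bond one position inward, and the internal alkene binds the catalyst much less well, so migration should stop at the propenyl ether.

Step 10
Reactants: 13 1-[(1R,2S,4S,5E)-1,4-dimethoxy-2-methylhept-5-en-1-yl]-2,5-dimethoxy-3-nitrobenzene
Product: 15 (2S,4S,5R)-5-(2,5-dimethoxy-3-nitrophenyl)-2,5-dimethoxy-4-methylpentanal, via ozonide 14 (not isolated)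
Conditions: O3, CH2Cl2, −78 °C; PPh3, −78 °C to rt; used crude
Reagents that add atoms: ozone, [O-][O+]=O
Why: Ozonolysis with reductive work-up cuts the propenyl group down to the C11 aldehyde; the nitro-deactivated arene and the C12 centre are not touched.

Step 11
Reactants: 15 (2S,4S,5R)-5-(2,5-dimethoxy-3-nitrophenyl)-2,5-dimethoxy-4-methylpentanal
Product: 17 (3S,4R,5S,7S,8R)-8-(2,5-dimethoxy-3-nitrophenyl)-5,8-dimethoxy-3,7-dimethyloct-1-en-4-ol, via borinate ester 16 (not isolated)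
Conditions: cis-2-butene, KOt-Bu, n-BuLi, THF, −78 to −45 °C; (+)-Ipc2BOMe, −78 °C; BF3·OEt2; then 15, −78 °C; 3 M NaOH, 30% H2O2, 0 °C to rt
Reagents that add atoms: (Z)-crotyldiisopinocampheylborane, made in the flask from cis-2-butene, C/C=C\CB([C@H]1C[C@H]2C[C@@H]([C@@H]1C)C2(C)C)[C@H]1C[C@H]2C[C@@H]([C@@H]1C)C2(C)C
Why: Brown crotylboration; the Z-crotyl geometry gives 10,11-syn, the Ipc ligands direct attack to the Re face (11R), and this is also the face the α-methoxy aldehyde prefers (polar Felkin–Anh, 11,12-anti), so reagent and substrate are matched.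

Step 12
Reactants: 17 (3S,4R,5S,7S,8R)-8-(2,5-dimethoxy-3-nitrophenyl)-5,8-dimethoxy-3,7-dimethyloct-1-en-4-ol
Product: 18 1-[(1R,2S,4S,5R,6S)-1,4,5-trimethoxy-2,6-dimethyloct-7-en-1-yl]-2,5-dimethoxy-3-nitrobenzene
Conditions: Me3OBF4, 1,8-bis(dimethylamino)naphthalene, 4 Å MS, CH2Cl2, rt to 35 °C
Reagents that add atoms: trimethyloxonium tetrafluoroborate, C[O+](C)C.F[B-](F)(F)F
Why: Base-free Meerwein methylation of the hindered C11 alcohol.

Step 13
Reactants: 18 1-[(1R,2S,4S,5R,6S)-1,4,5-trimethoxy-2,6-dimethyloct-7-en-1-yl]-2,5-dimethoxy-3-nitrobenzene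
Product: 20 (2R,3R,4S,6S,7R)-7-(2,5-dimethoxy-3-nitrophenyl)-3,4,7-trimethoxy-2,6-dimethylheptanal, via ozonide 19 (not isolated)
Conditions: O3, CH2Cl2, −78 °C; PPh3, −78 °C to rt; used crude
Reagents that add atoms: ozone, [O-][O+]=O
Why: Ozonolysis of the vinyl group gives the C9 aldehyde under neutral conditions, so the C10 centre should survive.

Step 14
Reactants: 20 (2R,3R,4S,6S,7R)-7-(2,5-dimethoxy-3-nitrophenyl)-3,4,7-trimethoxy-2,6-dimethylheptanal; 21 ethyltriphenylphosphonium iodide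
Product: 22 1-[(1R,2S,4S,5R,6S,7Z)-8-iodo-1,4,5-trimethoxy-2,6-dimethylnon-7-en-1-yl]-2,5-dimethoxy-3-nitrobenzene
Conditions: 21, n-BuLi, THF, 0 °C; I2, −78 °C; NaN(SiMe3)2, −20 °C; then 20, −78 to −20 °C
Reagents that add atoms: iodine, [I][I]
Why: Stork–Zhao-type Wittig olefination with the α-iodo ylide Ph3P=C(I)CH3; the kinetically formed cis-oxaphosphetane collapses to the (Z)-iodoalkene with iodine cis to C10.

Step 15
Reactants: 22 1-[(1R,2S,4S,5R,6S,7Z)-8-iodo-1,4,5-trimethoxy-2,6-dimethylnon-7-en-1-yl]-2,5-dimethoxy-3-nitrobenzene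
Product: 23 3-[(1R,2S,4S,5R,6S,7Z)-8-iodo-1,4,5-trimethoxy-2,6-dimethylnon-7-en-1-yl]-2,5-dimethoxyaniline
Conditions: Fe powder, NH4Cl, EtOH/H2O (4:1), 70 °C
Reagents that add atoms: none
Why: Béchamp-type nitro reduction by electron transfer from iron under near-neutral conditions, which leaves the alkenyl iodide and the ethers intact.

**Acid segment (C1–C7)**

Step 16
Reactants: 24 (S)-but-3-ene-1,2-diol
Product: 25 (S)-1-[(tert-butyldimethylsilyl)oxy]but-3-en-2-ol
Conditions: TBSCl (1.0 equiv), imidazole, CH2Cl2, −10 °C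
Reagents that add atoms: tert-butyldimethylsilyl chloride, CC(C)(C)[Si](C)(C)Cl
Why: Silylation goes to the less hindered primary hydroxyl.

Step 17
Reactants: 25 (S)-1-[(tert-butyldimethylsilyl)oxy]but-3-en-2-ol
Product: 26 (S)-tert-butyl[(2-methoxybut-3-en-1-yl)oxy]dimethylsilane
Conditions: Me3OBF4, 1,8-bis(dimethylamino)naphthalene, 4 Å MS, CH2Cl2, rt
Reagents that add atoms: trimethyloxonium tetrafluoroborate, C[O+](C)C.F[B-](F)(F)F
Why: Base-free Meerwein methylation; no alkoxide is formed, so the silyl group cannot migrate to the secondary oxygen.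

Step 18
Reactants: 26 (S)-tert-butyl[(2-methoxybut-3-en-1-yl)oxy]dimethylsilane
Product: 28 (R)-3-[(tert-butyldimethylsilyl)oxy]-2-methoxypropanal, via ozonide 27 (not isolated)
Conditions: O3, CH2Cl2, −78 °C; PPh3, −78 °C to rt; used crude
Reagents that add atoms: ozone, [O-][O+]=O
Why: Ozonolysis of the vinyl group gives the α-methoxy aldehyde without acid or base, so the centre that becomes C6 is kept.

Step 19
Reactants: 28 (R)-3-[(tert-butyldimethylsilyl)oxy]-2-methoxypropanal
Product: 29 methyl (2Z,4S)-5-[(tert-butyldimethylsilyl)oxy]-4-methoxypent-2-enoate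
Conditions: (CF3CH2O)2P(O)CH2CO2Me, KN(SiMe3)2, 18-crown-6, THF, −78 °C
Reagents that add atoms: methyl bis(2,2,2-trifluoroethyl)phosphonoacetate, COC(=O)CP(=O)(OCC(F)(F)F)OCC(F)(F)F
Why: Still–Gennari olefination; the electron-poor phosphonate eliminates fast from the kinetic adduct and gives the Z-enoate (the future 4Z alkene).

Step 20
Reactants: 29 methyl (2Z,4S)-5-[(tert-butyldimethylsilyl)oxy]-4-methoxypent-2-enoate
Product: 30 (2Z,4S)-5-[(tert-butyldimethylsilyl)oxy]-4-methoxypent-2-en-1-ol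
Conditions: i-Bu2AlH (2.2 equiv), CH2Cl2, −78 °C
Reagents that add atoms: none
Why: 1,2-Reduction of the enoate to the allylic alcohol by the aluminium hydride, with the Z geometry retained.

Step 21
Reactants: 30 (2Z,4S)-5-[(tert-butyldimethylsilyl)oxy]-4-methoxypent-2-en-1-ol
Product: 31 (2Z,4S)-5-[(tert-butyldimethylsilyl)oxy]-4-methoxypent-2-enal
Conditions: Dess–Martin periodinane, pyridine, CH2Cl2, 0 °C; used at once
Reagents that add atoms: none
Why: Buffered Dess–Martin oxidation is fast and neutral, which limits Z to E isomerisation of the enal.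

Step 22
Reactants: 31 (2Z,4S)-5-[(tert-butyldimethylsilyl)oxy]-4-methoxypent-2-enal
Product: 32 ethyl (2Z,4Z,6S)-7-[(tert-butyldimethylsilyl)oxy]-6-methoxy-2-methylhepta-2,4-dienoate
Conditions: (CF3CH2O)2P(O)CH(CH3)CO2Et, KN(SiMe3)2, 18-crown-6, THF, −78 °C
Reagents that add atoms: ethyl 2-[bis(2,2,2-trifluoroethoxy)phosphoryl]propanoate, CCOC(=O)C(C)P(=O)(OCC(F)(F)F)OCC(F)(F)F
Why: Still–Gennari olefination with the α-methyl phosphonate gives the Z-trisubstituted alkene, with the ester cis to C4.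

Step 23
Reactants: 32 ethyl (2Z,4Z,6S)-7-[(tert-butyldimethylsilyl)oxy]-6-methoxy-2-methylhepta-2,4-dienoate
Product: 33 (2Z,4Z,6S)-7-[(tert-butyldimethylsilyl)oxy]-6-methoxy-2-methylhepta-2,4-dienoic acid
Conditions: LiOH, THF/MeOH/H2O, rt; then 1 M HCl to pH 4
Reagents that add atoms: lithium hydroxide, [Li+].[OH-]
Why: Saponification of the ethyl ester; the primary silyl ether tolerates aqueous hydroxide at room temperature.

**Union, ring closure and end game**

Step 24
Reactants: 23 3-[(1R,2S,4S,5R,6S,7Z)-8-iodo-1,4,5-trimethoxy-2,6-dimethylnon-7-en-1-yl]-2,5-dimethoxyaniline; 33 (2Z,4Z,6S)-7-[(tert-butyldimethylsilyl)oxy]-6-methoxy-2-methylhepta-2,4-dienoic acid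
Product: 35 seco anilide silyl ether (N-aryl (2Z,4Z,6S)-dienamide of 23 with C7–OTBS), via acid chloride 34 (not isolated)
Conditions: 33, 1-chloro-N,N,2-trimethylprop-1-en-1-amine, CH2Cl2, 0 °C; then 23, 2,6-lutidine, 0 °C to rt
Reagents that add atoms: none
Why: The acid chloride is made under neutral conditions with the Ghosez reagent and acylates the aniline; no nucleophilic catalyst is present, so the (2Z)-enoyl unit should not isomerise.

Step 25
Reactants: 35 seco anilide silyl ether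
Product: 36 seco anilide C7 alcohol
Conditions: HF·pyridine, pyridine, THF, 0 °C to rt
Reagents that add atoms: none
Why: Fluoride-driven cleavage of the primary silyl ether; buffered HF leaves the methyl ethers, dienamide and alkenyl iodide alone.

Step 26
Reactants: 36 seco anilide C7 alcohol
Product: 37 seco (Z)-alkenyl iodide aldehyde
Conditions: Dess–Martin periodinane (1.2 equiv), pyridine, CH2Cl2, 0 °C, 30 min; filtered and used at once
Reagents that add atoms: none
Why: Buffered Dess–Martin oxidation gives the aldehyde without acid or base, as needed because C6–H is α to the carbonyl and allylic; the short time and small excess spare the anilide.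

Step 27
Reactants: 37 seco (Z)-alkenyl iodide aldehyde
Product: 38 macrolactam C7 alcohol (7S)
Conditions: CrCl2 (15 equiv), NiCl2 (1 mol % of the CrCl2), degassed DMSO/THF (3:1), 37 added by syringe pump to 0.002 M, rt; then H2O
Reagents that add atoms: none
Why: CrCl2 reduces NiCl2 to zerovalent nickel, which inserts into the C8–I bond with retention; transmetalation gives an alkenyl species of trivalent chromium that adds to the C7 aldehyde, and water frees the alcohol from the chromium alkoxide. The closest known reaction type is the Nozaki–Hiyama–Kishi macrocyclisation of iodoalkene aldehydes to cyclic allylic alcohols. Ring B (19-membered) closes in the 19-exo-trig mode at the aldehyde carbon, helped by high dilution and by the anilide and (2Z,4Z)-diene segments, which stiffen the chain. The new C7 centre must be S (6,7-syn); this is the face attacked when chromium bridges the carbonyl oxygen and the C6 methoxy group (chelate model), with the conformation of the closing ring as the second control element, and the sense of addition is not assured in advance. The step also needs retention of the 8Z geometry, which the configurationally stable alkenylchromium secures, and selectivity for the aldehyde over the amide and arene, which the low basicity of the organochromium secures. The oxidation of step 26 and this step are run back to back because 37 can epimerise at C6 or move its C4=C5 bond into conjugation.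

Step 28
Reactants: 38 macrolactam C7 alcohol
Product: 40 macrolactam C7 carbamate (hydroquinone dimethyl ether), via trichloroacetyl carbamate 39 (not isolated)
Conditions: Cl3CC(O)NCO, CH2Cl2, 0 °C; then K2CO3 (cat.), MeOH, rt
Reagents that add atoms: trichloroacetyl isocyanate, O=C=NC(=O)C(Cl)(Cl)Cl
Why: The allylic alcohol adds to the acyl isocyanate and methanolysis removes the trichloroacetyl group, giving the primary carbamate with retention at C7.

Step 29
Reactants: 40 macrolactam C7 carbamate (hydroquinone dimethyl ether)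
Product: 41 quinone (C18, C21 dione)
Conditions: (NH4)2Ce(NO3)6 (2.5 equiv), MeCN/H2O (4:1), −10 °C
Reagents that add atoms: water, O
Why: Oxidative demethylation of a para-dimethoxyarene to the para-quinone by single-electron oxidation and attack of water; the amido-substituted ring is the most electron-rich site of the molecule.

Step 30
Reactants: 41 quinone
Product: 42 target hydroquinone CNP0109452.1
Conditions: Na2S2O4, EtOAc/H2O, rt, under argon
Reagents that add atoms: none
Why: Dithionite reduces the quinone to the hydroquinone by two-electron transfer without touching alkenes, carbamate or amide; the product is kept under inert gas.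

**Compound list**

1 | 2-hydroxy-5-methoxybenzaldehyde | COc1ccc(O)c(C=O)c1 | starting material
2 | 2-hydroxy-5-methoxy-3-nitrobenzaldehyde | O=Cc1cc(OC)cc(c1O)[N+](=O)[O-] | intermediate
3 | 2,5-dimethoxy-3-nitrobenzaldehyde | O=Cc1cc(OC)cc(c1OC)[N+](=O)[O-] | intermediate
4 | O-bis(isopinocampheyl)boryl ether (borinate ester) of 5 | C=C[C@H](C)[C@@H](OB([C@H]1C[C@H]2C[C@@H]([C@@H]1C)C2(C)C)[C@H]1C[C@H]2C[C@@H]([C@@H]1C)C2(C)C)c1cc(OC)cc(c1OC)[N+](=O)[O-] | intermediate
5 | (1R,2S)-1-(2,5-dimethoxy-3-nitrophenyl)-2-methylbut-3-en-1-ol | C=C[C@H](C)[C@@H](O)c1cc(OC)cc(c1OC)[N+](=O)[O-] | intermediate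
6 | 1-[(1R,2S)-1-methoxy-2-methylbut-3-en-1-yl]-2,5-dimethoxy-3-nitrobenzene | C=C[C@H](C)[C@@H](OC)c1cc(OC)cc(c1OC)[N+](=O)[O-] | intermediate
7 | 9-[(3S,4R)-4-(2,5-dimethoxy-3-nitrophenyl)-4-methoxy-3-methylbutyl]-9-borabicyclo[3.3.1]nonane | B1(CC[C@H](C)[C@@H](OC)c2cc(OC)cc(c2OC)[N+](=O)[O-])C2CCCC1CCC2 | intermediate
8 | (3S,4R)-4-(2,5-dimethoxy-3-nitrophenyl)-4-methoxy-3-methylbutan-1-ol | OCC[C@H](C)[C@@H](OC)c1cc(OC)cc(c1OC)[N+](=O)[O-] | intermediate
9 | (3S,4R)-4-(2,5-dimethoxy-3-nitrophenyl)-4-methoxy-3-methylbutanal (C12 aldehyde) | O=CC[C@H](C)[C@@H](OC)c1cc(OC)cc(c1OC)[N+](=O)[O-] | intermediate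
10 | O-bis(isopinocampheyl)boryl ether (borinate ester) of 11 | C=CC[C@@H](OB([C@H]1C[C@H]2C[C@@H]([C@@H]1C)C2(C)C)[C@H]1C[C@H]2C[C@@H]([C@@H]1C)C2(C)C)C[C@H](C)[C@@H](OC)c1cc(OC)cc(c1OC)[N+](=O)[O-] | intermediate
11 | (4R,6S,7R)-7-(2,5-dimethoxy-3-nitrophenyl)-7-methoxy-6-methylhept-1-en-4-ol | C=CC[C@@H](O)C[C@H](C)[C@@H](OC)c1cc(OC)cc(c1OC)[N+](=O)[O-] | intermediate
12 | 1-[(1R,2S,4R)-1,4-dimethoxy-2-methylhept-6-en-1-yl]-2,5-dimethoxy-3-nitrobenzene | C=CC[C@@H](OC)C[C@H](C)[C@@H](OC)c1cc(OC)cc(c1OC)[N+](=O)[O-] | intermediate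
13 | 1-[(1R,2S,4S,5E)-1,4-dimethoxy-2-methylhept-5-en-1-yl]-2,5-dimethoxy-3-nitrobenzene | C/C=C/[C@@H](OC)C[C@H](C)[C@@H](OC)c1cc(OC)cc(c1OC)[N+](=O)[O-] | intermediate
14 | ozonide (1,2,4-trioxolane) of 13 | CC1OOC(O1)[C@@H](OC)C[C@H](C)[C@@H](OC)c1cc(OC)cc(c1OC)[N+](=O)[O-] | intermediate
15 | (2S,4S,5R)-5-(2,5-dimethoxy-3-nitrophenyl)-2,5-dimethoxy-4-methylpentanal (C11 aldehyde) | O=C[C@@H](OC)C[C@H](C)[C@@H](OC)c1cc(OC)cc(c1OC)[N+](=O)[O-] | intermediate
16 | O-bis(isopinocampheyl)boryl ether (borinate ester) of 17 | C=C[C@H](C)[C@@H](OB([C@H]1C[C@H]2C[C@@H]([C@@H]1C)C2(C)C)[C@H]1C[C@H]2C[C@@H]([C@@H]1C)C2(C)C)[C@@H](OC)C[C@H](C)[C@@H](OC)c1cc(OC)cc(c1OC)[N+](=O)[O-] | intermediate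
17 | (3S,4R,5S,7S,8R)-8-(2,5-dimethoxy-3-nitrophenyl)-5,8-dimethoxy-3,7-dimethyloct-1-en-4-ol | C=C[C@H](C)[C@@H](O)[C@@H](OC)C[C@H](C)[C@@H](OC)c1cc(OC)cc(c1OC)[N+](=O)[O-] | intermediate
18 | 1-[(1R,2S,4S,5R,6S)-1,4,5-trimethoxy-2,6-dimethyloct-7-en-1-yl]-2,5-dimethoxy-3-nitrobenzene | C=C[C@H](C)[C@@H](OC)[C@@H](OC)C[C@H](C)[C@@H](OC)c1cc(OC)cc(c1OC)[N+](=O)[O-] | intermediate
19 | ozonide (1,2,4-trioxolane) of 18 | C1OOC(O1)[C@H](C)[C@@H](OC)[C@@H](OC)C[C@H](C)[C@@H](OC)c1cc(OC)cc(c1OC)[N+](=O)[O-] | intermediate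
20 | (2R,3R,4S,6S,7R)-7-(2,5-dimethoxy-3-nitrophenyl)-3,4,7-trimethoxy-2,6-dimethylheptanal (C9 aldehyde) | O=C[C@H](C)[C@@H](OC)[C@@H](OC)C[C@H](C)[C@@H](OC)c1cc(OC)cc(c1OC)[N+](=O)[O-] | intermediate
21 | ethyltriphenylphosphonium iodide | CC[P+](c1ccccc1)(c1ccccc1)c1ccccc1.[I-] | starting material
22 | 1-[(1R,2S,4S,5R,6S,7Z)-8-iodo-1,4,5-trimethoxy-2,6-dimethylnon-7-en-1-yl]-2,5-dimethoxy-3-nitrobenzene | I/C(C)=C\[C@H](C)[C@@H](OC)[C@@H](OC)C[C@H](C)[C@@H](OC)c1cc(OC)cc(c1OC)[N+](=O)[O-] | intermediate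
23 | 3-[(1R,2S,4S,5R,6S,7Z)-8-iodo-1,4,5-trimethoxy-2,6-dimethylnon-7-en-1-yl]-2,5-dimethoxyaniline | I/C(C)=C\[C@H](C)[C@@H](OC)[C@@H](OC)C[C@H](C)[C@@H](OC)c1cc(OC)cc(c1OC)N | intermediate
24 | (S)-but-3-ene-1,2-diol | C=C[C@H](O)CO | starting material
25 | (S)-1-[(tert-butyldimethylsilyl)oxy]but-3-en-2-ol | C=C[C@H](O)CO[Si](C)(C)C(C)(C)C | intermediate
26 | (S)-tert-butyl[(2-methoxybut-3-en-1-yl)oxy]dimethylsilane | C=C[C@H](OC)CO[Si](C)(C)C(C)(C)C | intermediate
27 | ozonide (1,2,4-trioxolane) of 26 | C1OOC(O1)[C@H](OC)CO[Si](C)(C)C(C)(C)C | intermediate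
28 | (R)-3-[(tert-butyldimethylsilyl)oxy]-2-methoxypropanal | O=C[C@H](OC)CO[Si](C)(C)C(C)(C)C | intermediate
29 | methyl (2Z,4S)-5-[(tert-butyldimethylsilyl)oxy]-4-methoxypent-2-enoate | COC(=O)/C=C\[C@H](OC)CO[Si](C)(C)C(C)(C)C | intermediate
30 | (2Z,4S)-5-[(tert-butyldimethylsilyl)oxy]-4-methoxypent-2-en-1-ol | OC/C=C\[C@H](OC)CO[Si](C)(C)C(C)(C)C | intermediate
31 | (2Z,4S)-5-[(tert-butyldimethylsilyl)oxy]-4-methoxypent-2-enal | O=C/C=C\[C@H](OC)CO[Si](C)(C)C(C)(C)C | intermediate
32 | ethyl (2Z,4Z,6S)-7-[(tert-butyldimethylsilyl)oxy]-6-methoxy-2-methylhepta-2,4-dienoate | CCOC(=O)/C(C)=C\C=C/[C@H](OC)CO[Si](C)(C)C(C)(C)C | intermediate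
33 | (2Z,4Z,6S)-7-[(tert-butyldimethylsilyl)oxy]-6-methoxy-2-methylhepta-2,4-dienoic acid | OC(=O)/C(C)=C\C=C/[C@H](OC)CO[Si](C)(C)C(C)(C)C | intermediate
34 | (2Z,4Z,6S)-7-[(tert-butyldimethylsilyl)oxy]-6-methoxy-2-methylhepta-2,4-dienoyl chloride | ClC(=O)/C(C)=C\C=C/[C@H](OC)CO[Si](C)(C)C(C)(C)C | intermediate
35 | seco anilide silyl ether: amide of 23 with 33 (C7–OTBS, C8 alkenyl iodide) | I/C(C)=C\[C@H](C)[C@@H](OC)[C@@H](OC)C[C@H](C)[C@@H](OC)c1cc(OC)cc(c1OC)NC(=O)/C(C)=C\C=C/[C@H](OC)CO[Si](C)(C)C(C)(C)C | intermediate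
36 | seco anilide C7 alcohol | I/C(C)=C\[C@H](C)[C@@H](OC)[C@@H](OC)C[C@H](C)[C@@H](OC)c1cc(OC)cc(c1OC)NC(=O)/C(C)=C\C=C/[C@H](OC)CO | intermediate
37 | seco (Z)-alkenyl iodide aldehyde (C7 aldehyde, C8 iodide) | I/C(C)=C\[C@H](C)[C@@H](OC)[C@@H](OC)C[C@H](C)[C@@H](OC)c1cc(OC)cc(c1OC)NC(=O)/C(C)=C\C=C/[C@H](OC)C=O | intermediate
38 | macrolactam C7 alcohol (2Z,4Z,8Z; 6S,7S,10S,11R,12S,14S,15R; arene as dimethyl ether) | CO[C@H]1[C@@H](OC)C[C@H](C)[C@@H](OC)c2cc(OC)cc(c2OC)NC(=O)/C(C)=C\C=C/[C@H](OC)[C@@H](O)/C(C)=C\[C@@H]1C | intermediate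
39 | macrolactam C7 N-(trichloroacetyl)carbamate | CO[C@H]1[C@@H](OC)C[C@H](C)[C@@H](OC)c2cc(OC)cc(c2OC)NC(=O)/C(C)=C\C=C/[C@H](OC)[C@@H](OC(=O)NC(=O)C(Cl)(Cl)Cl)/C(C)=C\[C@@H]1C | intermediate
40 | macrolactam C7 carbamate, hydroquinone dimethyl ether | CO[C@H]1[C@@H](OC)C[C@H](C)[C@@H](OC)c2cc(OC)cc(c2OC)NC(=O)/C(C)=C\C=C/[C@H](OC)[C@@H](OC(N)=O)/C(C)=C\[C@@H]1C | intermediate
41 | macrolactam C7 carbamate, C18/C21 para-quinone | CO[C@H]1[C@@H](OC)C[C@H](C)[C@@H](OC)C2=CC(=O)C=C(C2=O)NC(=O)/C(C)=C\C=C/[C@H](OC)[C@@H](OC(N)=O)/C(C)=C\[C@@H]1C | intermediate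
42 | CNP0109452.1: macrolactam C7 carbamate, C18/C21 hydroquinone | CO[C@H]1[C@@H](OC)C[C@H](C)[C@@H](OC)c2cc(O)cc(c2O)NC(=O)/C(C)=C\C=C/[C@H](OC)[C@@H](OC(N)=O)/C(C)=C\[C@@H]1C | target

**Count and risk**

Total step count: 30 (15 for the arene segment, 8 for the acid segment, 7 from union to target).
Longest linear sequence: 22 steps (steps 1–15, then 24–30).

Steps most likely to fail:

1. Step 27 (ring closure). The chromium reagent may add to the other face of the aldehyde (Felkin–Anh sense, hydroxyl anti to the C6 methoxy group), and ring closure competes with reduction of the C–I bond and with dimer formation. The fallback deals with the facial problem and sets C7 by ketone reduction instead of C–C bond formation. It sets out from 37 and comes back at 38. The cyclisation is run as in step 27 and its product is taken on as the 7-epimeric macrolactam alcohol F1, alone or mixed with 38. Dess–Martin periodinane with pyridine oxidises it to the macrocyclic C7 enone F2. Reduction of F2 with (S)-2-methyl-CBS-oxazaborolidine and catecholborane in toluene at −78 °C should deliver hydride anti to the C6 methoxy group, which for hydride addition is the Felkin–Anh sense and leads to the 6,7-syn alcohol 38. The catalyst antipode is chosen on the premise that the alkenyl group acts as the larger ketone substituent.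

2. Step 14 (iodo-olefination). The hindered α-iodo ylide adds slowly, so it may act as a base instead (epimerisation at C10, loss of methanol across C10–C11), and the Z selectivity may erode. The fallback builds the halide in stages; it sets out from 20 and comes back at 22. CBr4 and PPh3 with 2,6-lutidine in CH2Cl2 at 0 °C convert the aldehyde into the 1,1-dibromoalkene F3. Negishi coupling with MeZnCl and catalytic Pd(t-Bu3P)2 in THF replaces only the bromine trans to the chain and gives the (Z)-2-bromoalkene F4. Copper-catalysed halogen exchange (CuI, NaI, trans-N,N'-dimethylcyclohexane-1,2-diamine, dioxane, 110 °C) proceeds with retention and returns 22.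

3. Step 22, together with the enal of step 21 (diene geometry). The γ-alkoxy Z-enal may isomerise to the E-enal before or during olefination, which would carry a 4E impurity into the acid. The fallback makes the C4–C5 bond as an alkyne and reduces it last; it sets out from 28 and comes back at 32. Corey–Fuchs reaction (CBr4, PPh3, CH2Cl2, 0 °C) gives the dibromoalkene F5. Treatment with n-BuLi (2.1 equiv) in THF at −78 °C and then DMF gives the ynal F6. Still–Gennari olefination with the phosphonate of step 22 gives the (Z)-enynoate F7. Semi-reduction with Zn(Cu/Ag) in MeOH/H2O sets the 4Z alkene by cis addition of hydrogen and returns 32.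

Further compounds
F1 | step 27 | 7-epi macrolactam alcohol (7R) | CO[C@H]1[C@@H](OC)C[C@H](C)[C@@H](OC)c2cc(OC)cc(c2OC)NC(=O)/C(C)=C\C=C/[C@H](OC)[C@H](O)/C(C)=C\[C@@H]1C
F2 | step 27 | macrocyclic C7 enone | CO[C@H]1[C@@H](OC)C[C@H](C)[C@@H](OC)c2cc(OC)cc(c2OC)NC(=O)/C(C)=C\C=C/[C@H](OC)C(=O)/C(C)=C\[C@@H]1C
F3 | step 14 | 1-[(1R,2S,4S,5R,6S)-8,8-dibromo-1,4,5-trimethoxy-2,6-dimethyloct-7-en-1-yl]-2,5-dimethoxy-3-nitrobenzene | BrC(Br)=C[C@H](C)[C@@H](OC)[C@@H](OC)C[C@H](C)[C@@H](OC)c1cc(OC)cc(c1OC)[N+](=O)[O-]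
F4 | step 14 | 1-[(1R,2S,4S,5R,6S,7Z)-8-bromo-1,4,5-trimethoxy-2,6-dimethylnon-7-en-1-yl]-2,5-dimethoxy-3-nitrobenzene | Br/C(C)=C\[C@H](C)[C@@H](OC)[C@@H](OC)C[C@H](C)[C@@H](OC)c1cc(OC)cc(c1OC)[N+](=O)[O-]
F5 | step 22 | (S)-tert-butyl[(4,4-dibromo-2-methoxybut-3-en-1-yl)oxy]dimethylsilane | BrC(Br)=C[C@H](OC)CO[Si](C)(C)C(C)(C)C
F6 | step 22 | (S)-5-[(tert-butyldimethylsilyl)oxy]-4-methoxypent-2-ynal | O=CC#C[C@H](OC)CO[Si](C)(C)C(C)(C)C
F7 | step 22 | ethyl (2Z,6S)-7-[(tert-butyldimethylsilyl)oxy]-6-methoxy-2-methylhept-2-en-4-ynoate | CCOC(=O)/C(C)=C\C#C[C@H](OC)CO[Si](C)(C)C(C)(C)C
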